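All runs were generated by integration on assumed constants; noise was put on by code.

The constant I need first is the one that carries X into L, and oak shows it at work.

| setting | maple | ash | oak | autumn | midnight | dusk | noon |
|---|---|---|---|---|---|---|---|
| Z | 16 mM | 16 mM | 32 mM | 16 mM | 16 mM | 16 mM | 16 mM |
| Q | 16 mM | 16 mM | 32 mM | 16 mM | 16 mM | 16 mM | 16 mM |
| G | 0.60 equiv | 0.90 equiv | 1.2 equiv | 1.20 equiv | 1.20 equiv | 1.20 equiv | 1.20 equiv |
| J | 4.8 mol% | 4.8 mol% | 4.8 mol% | 4.8 mol% | 4.8 mol% | 4.8 mol% | 4.8 mol% |
| temperature | 35 °C | 85 °C | 35 °C | 70 °C | 100 °C | 130 °C | 40 °C |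
| remark | run made earlier | run made earlier | run made earlier |  |  |  |  |
| time |  |  |  | 15 h | 15 h | 15 h | 15 h |

| run | time / h | X / % | L / % | Z / % |
|---|---|---|---|---|
| maple | 15.0 | 10.8 | 9.1 | 32.1 |
| maple | 30.0 | 13.8 | 12.3 | 27.5 |
| maple | 60.0 | 15.2 | 14.7 | 24.0 |
| maple | 72.0 | 14.6 | 13.8 | 24.4 |
| ash | 0.667 | 15.8 | 15.6 | 23.2 |
| ash | 2.00 | 21.2 | 20.4 | 14.6 |
| ash | 4.00 | 21.0 | 21.7 | 12.6 |
| ash | 6.00 | 22.9 | 22.2 | 12.4 |
| oak | 6.00 | 22.2 | 16.7 | 16.6 |
| oak | 12.0 | 25.0 | 22.9 | 10.7 |
| oak | 30.0 | 28.7 | 27.6 | 5.5 |
| oak | 72.0 | 28.9 | 29.8 | 2.0 |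

(standard deviation of a reading: 0.5 percentage points)

- the flask that comes out highest in share of X in all that became X or L, or "all alike" when all lie within 1.5 percentage points (autumn / midnight / dusk / noon / all alike)
- share of X in all that became X or L, autumn
- share of X in all that became X or L, midnight
- share of X in all that became X or L, dusk
- share of X in all that became X or L, noon

- J is single-handed; Z and Q are mirror images of each other, charged as a racemate, each of them at the stated concentration

I take lost Z to become X and lost Q to become L. In oak, between 6.00 h and 12.0 h, Z falls by 5.9 percentage points while X and L together gain 9 points. So the feed favours X by 2.8 points, yet the excess of X over L shrinks from 5.5 points to 2.1 points. Exchange must have removed both amounts. Integrated over the mean excess, they give a first-order exchange constant of 0.272 h⁻¹, a reading with all its scatter.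

Now I fold this into one number, E: the feed gap per hour, divided by the exchange constant and by X and L together, and oak at 12.0 h gives E = 0.0358. It says what excess the feed can hold against exchange, which is kinetic against thermodynamic control, and the share of X, as a fraction, is 0.5 plus E divided by 2.

Noon is charged with G and J each at the oak concentration divided by 2. Assuming the feed follows the product of these two charges, and at similar conversion, noon's E is 0.00896, a quarter of oak's. That puts noon 0.45 points above even, inside the margin. One number is not quite enough, since it ignores the warmer bath, but ash already reads 50.3% at its first point. So I reckon all alike.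

The forecast differs: 50.4%, 50.2%, 50%, 52.7%, and noon: “Noon is the likely highest, though only marginally above the 1.5-point threshold.”

The flasks give all alike: autumn 50.0%, midnight 50.0%, dusk 50.0%, noon 50.9%.

    X ⇌ L (k = 9.78 × 10⁻⁵ s⁻¹, Ea = 96.0 kJ mol⁻¹)
    2 J ⇌ D, settled at all times (K = 1200 L mol⁻¹, ΔH = −50.0 kJ mol⁻¹)
    G + J + Q → J + L (k = 0.643 L² mol⁻² s⁻¹, Ea = 48.0 kJ mol⁻¹)
    G + J + Z → J + X (k = 5.71 L² mol⁻² s⁻¹, Ea = 49.0 kJ mol⁻¹)
    (constants at 40 °C)

In noon, the exchange half-life of 0.984 h is shorter than the 15 h run. Noon's E comes out at 0.0190, against my 0.00896. A neighbour of noon charged with 4.80 equiv of G has Z down to 0.0452% at 15.0 h, and its share is 49.0%. Its E is −0.0206, which is −0.576 times oak's 0.0358.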